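In these flasks a lower temperature may buy a cleaner product, but it also costs time, and two chemists dispute which of these counts.

| setting | delta | zeta | theta | eta |
|---|---|---|---|---|
| starting material | 0.10 M | 0.10 M | 0.10 M | 0.10 M |
| reagent | 0.250 M | 0.250 M | 0.250 M | 0.250 M |
| temperature | 20 °C |  | −10 °C | 5 °C |
| time | 2.5 h | 2.5 h | 2.5 h | 2.5 h |
| remark |  | at 20 °C until 30 min, from then on at −10 °C |  |  |

* the flask with the highest amount of target, in percent of the starting material charged ("all alike" if they lie within 1.5 percentage points) (delta / zeta / theta / eta / all alike)
* final target, as a percentage of the starting material charged, in delta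
* final target, as a percentage of the starting material charged, in zeta
* final target, as a percentage of the starting material charged, in theta
* final target, as a percentage of the starting material charged, in eta

- target is meant together with its crystals
- solid, in amounts per volume of the solution: crystals
- the constants hold at 20 °C; other temperatures follow from the activation energies and enthalpies

    starting material + reagent → intermediate A (k1 = 0.0098 M⁻¹ s⁻¹, Ea1 = 67.0 kJ mol⁻¹)
    intermediate A ⇌ intermediate B (K2 = 25, k2 = 5.2 × 10⁻⁴ s⁻¹, Ea2 = 99.0 kJ mol⁻¹, ΔH2 = 9.00 kJ mol⁻¹)
    reagent + intermediate B → intermediate C (k3 = 9.2 × 10⁻⁴ M⁻¹ s⁻¹, Ea3 = 69.0 kJ mol⁻¹)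
    intermediate C ⇌ intermediate D (K4 = 1.5, k4 = 5.1 × 10⁻⁴ s⁻¹, Ea4 = 90.0 kJ mol⁻¹, ΔH4 = −58.0 kJ mol⁻¹)
    reagent + intermediate B → target (k5 = 0.0030 M⁻¹ s⁻¹, Ea5 = 64.0 kJ mol⁻¹)
    crystals ⇌ target, rate k6*(cs6 - [target]) while solid is left; crystals form when [target] > cs6 (cs6 = 39 mM, k6 = 0.0038 s⁻¹)
    (constants at 20 °C)

In words: starting material and reagent give intermediate A, which turns reversibly into intermediate B. Intermediate B then meets reagent in two ways, to target or to intermediate C, and intermediate C turns reversibly into intermediate D.

The first chemist looks at that fork. Both branches carry [reagent] and [intermediate B] to the same power, so their rates keep a fixed ratio at a given temperature, however [reagent] falls. The share of the fork going to target (the selectivity) is 76.5% at 20 °C. In theta it is 80.5%, which is higher, as the branch to intermediate C has the larger activation energy. So she backs theta.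

The second chemist answers that a share counts what has reached the fork. Intermediate A must first pass step 2, whose activation energy is 99.0 kJ mol⁻¹, above the 64.0 kJ mol⁻¹ of the step to target. He integrates that forward rate by itself. The fraction of intermediate A passed is at most one minus the exponential of minus the passage count. In delta that count is 4.68: the forward rate constant of step 2 times the time spent at it. The same count is 0.0456 in theta, 0.524 in eta and 0.973 in zeta, where the warm half hour supplies more of it than the cold remainder.

Waiting for intermediate A and falling back can lower the passed fraction but not raise it, so share times passed fraction is a ceiling on target. For delta the ceiling is 75.8%. For theta it is 3.59%, far lower. I side with him and rank the flasks by ceiling, giving zeta and eta the theta share as a generous figure. That picks delta.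

The forecast, on his side, named delta, with 64% in delta, 17% in zeta, 0.15% in theta and 10% in eta, saying of theta “so almost nothing passes through”.

The simulation gives delta as the best flask: 64.8% in delta, 17.2% in zeta, 0.137% in theta and 10.0% in eta, each under its ceiling.

Theta ends at 0.137% of target, with intermediate A at 55.0%. The first chemist's view gets a region where the passage count is large, as in eta left long. Eta, left for 25.0 h, reaches a count of 5.24, above the 4.68 of delta at its asked time. At 25.0 h, target makes up 78.5% of target and intermediates C and D in eta, against 76.5% in delta, the order she claimed.

Take the charges of theta at 15 °C. The passage count there is 2.31, which with the theta share gives a ceiling of 72.5%. That flask gives 47.6% of target, with intermediate A down to 13.8%.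

The numbers were drawn at random within sensible limits; the run is a simulation.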